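**Plan**
Numbering (germacrane): ring C1–C10 with C1=C10 (C14 = CHO on C10) and C4=C5 (C15 = CH2OH on C4); C6 carries the lactone oxygen, C8 the ester, C7 the lactone carbon C11 (C12 = C=O, C13 = CH2).
Retrosynthesis: remove the O8 ester, the C11=C13 methylene and the C12–O6 lactone bond, move C1=C10 back to C1=C2, then cut C3–C4 of the ten-membered ring by a retro-[3,3] shift that re-forms C1–C6 and leads to cyclohexanol 19.
Enabling feature: C4 is an sp2 carbon joined through C5 to the oxygenated C6, and C3 is joined through C2 to C1; C6(O)–C5=C4 is what a propargylic alkoxide leaves behind and C3–C2=C1 what a vinyl group leaves behind when both sit on adjacent carbons C6 and C1 of the ring C6–C7–C8–C9–C10–C1.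
Forward: substituted cyclohexane (steps 1–12), ring expansion to the ten-membered ring (step 13), cis-fused lactone (step 16), then methylene, ester and enal.
Stereochemistry: C8 by Corey–Bakshi–Shibata reduction; C7 by hydroboration anti to the C8 ether; C6 by chelation-controlled reduction; C4=C5 geometry by protonation of the allenolate; C1=C10 geometry by thermodynamic equilibration.

Key step: step 13

Remark: PMBO = (4-methoxybenzyl)oxy, TESO = triethylsilyloxy, TBSO = tert-butyldimethylsilyloxy; 1 is taken as commercial; the configurations drawn at C1 and C10 (15–19) and at the carbinol carbon of 19 are the expected major ones and are erased later (steps 13 and 20), so epimers there converge; the axial chirality of allenolate 21 is left open.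

Step 1
Reactants: 1 2-iodocyclohex-2-en-1-one
Product: 2 (R)-2-iodocyclohex-2-en-1-ol
Conditions: (S)-2-methyl-CBS-oxazaborolidine (10 mol %), BH3·SMe2, THF, −20 °C
Reagents that add atoms: none
Why: Corey–Bakshi–Shibata reduction in which the α-iodovinyl group acts as the large substituent, so the (S)-catalyst should give the (R)-carbinol that becomes C8.

Step 2
Reactants: 2 (R)-2-iodocyclohex-2-en-1-ol
Product: 3 (6R)-1-iodo-6-(PMBO)cyclohex-1-ene
Conditions: NaH, 4-methoxybenzyl chloride, Bu4NI (cat.), DMF, 0 °C to 25 °C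
Reagents that add atoms: 4-methoxybenzyl chloride COc1ccc(CCl)cc1
Why: Williamson ether synthesis; the PMB ether should later direct two face-selective steps and be removable oxidatively.

Step 3
Reactants: 3 (6R)-1-iodo-6-(PMBO)cyclohex-1-ene
Product: 5 2-[(6R)-6-(PMBO)cyclohex-1-en-1-yl]ethan-1-ol, via vinyllithium 4 (not isolated)
Conditions: t-BuLi (2.1 equiv), Et2O, −78 °C; oxirane, BF3·OEt2, −78 °C
Reagents that add atoms: oxirane C1CO1
Why: Iodine–lithium exchange and BF3-assisted opening of oxirane by the vinyllithium should attach the two-carbon arm C11–C12 at C7 without touching C8.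

Step 4
Reactants: 5 2-[(6R)-6-(PMBO)cyclohex-1-en-1-yl]ethan-1-ol
Product: 6 (6R)-6-(PMBO)-1-[2-(TESO)ethyl]cyclohex-1-ene
Conditions: Et3SiCl, imidazole, CH2Cl2, 0 °C
Reagents that add atoms: chlorotriethylsilane CC[Si](Cl)(CC)CC
Why: Standard silylation of the primary alcohol.

Step 5
Reactants: 6 (6R)-6-(PMBO)-1-[2-(TESO)ethyl]cyclohex-1-ene
Product: 8 (1R,2S,3R)-3-(PMBO)-2-[2-(TESO)ethyl]cyclohexan-1-ol, via alkylborane 7 (not isolated)
Conditions: 9-BBN, THF, 65 °C; then NaOH, H2O2, 0 °C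
Reagents that add atoms: hydrogen peroxide OO
Why: Hydroboration–oxidation in which boron should add to the less substituted C6 and hydrogen to C7 on the face anti to the allylic PMB ether, placing the C7 side chain cis to O8 and so setting C7.

Step 6
Reactants: 8 cyclohexanol (product of step 5)
Product: 9 (2R,3R)-3-(PMBO)-2-[2-(TESO)ethyl]cyclohexan-1-one
Conditions: Dess–Martin periodinane, CH2Cl2, 0 °C to 25 °C
Reagents that add atoms: none
Why: Dess–Martin oxidation under near-neutral conditions that should leave the epimerisable C7 centre and the β-alkoxy group intact.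

Step 7
Reactants: 9 cyclohexanone (product of step 6)
Product: 11 (5R,6R)-5-(PMBO)-6-[2-(TESO)ethyl]cyclohex-2-en-1-one, via trimethylsilyl enol ether 10 (not isolated)
Conditions: LiN(iPr)2, Me3SiCl, THF, −78 °C; then Pd(OAc)2 (10 mol %), O2 (1 atm), DMSO, 25 °C
Reagents that add atoms: none
Why: Kinetic deprotonation at the unsubstituted C1 methylene (not at the substituted C7) followed by Saegusa–Ito oxidation should give the C1=C10 enone.

Step 8
Reactants: 11 cyclohexenone (product of step 7)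
Product: 12 (5R,6R)-2-iodo-5-(PMBO)-6-[2-(TESO)ethyl]cyclohex-2-en-1-one
Conditions: I2, pyridine, CH2Cl2, 0 °C to 25 °C
Reagents that add atoms: iodine II
Why: α-Iodination of the enone by pyridine addition, iodination and elimination (Baylis–Hillman-type mechanism).

Step 9
Reactants: 12 α-iodoenone (product of step 8)
Product: 13 (5R,6R)-2-ethenyl-5-(PMBO)-6-[2-(TESO)ethyl]cyclohex-2-en-1-one
Conditions: tributyl(vinyl)stannane, PdCl2(PhCN)2 (5 mol %), AsPh3, CuI, NMP, 25 °C; product used at once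
Reagents that add atoms: tributyl(vinyl)stannane C=C[Sn](CCCC)(CCCC)CCCC
Why: Stille coupling under neutral conditions that should neither epimerise C7 nor eliminate the β-alkoxy group.

Step 10
Reactants: 13 2-vinyl enone (product of step 9)
Product: 15 (2S,3R,5R,6R)-3-(1,3-dithian-2-yl)-2-ethenyl-5-(PMBO)-6-[2-(TESO)ethyl]cyclohexan-1-one, via lithium dienolate 14 (not isolated)
Conditions: 1,3-dithiane, n-BuLi, THF, −30 °C; then 13, HMPA, −78 °C; then AcOH, −78 °C
Reagents that add atoms: 1,3-dithiane C1CSCSC1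
Why: Conjugate addition of the Corey–Seebach formyl anion equivalent (HMPA favours the 1,4-mode) should occur at C10 anti to the pseudoaxial C8 ether, and kinetic α-protonation of the dienolate should give the β,γ-unsaturated 2-vinyl ketone.

Step 11
Reactants: 15 dithianyl ketone (product of step 10)
Product: 16 (2S,3R,5R,6R)-3-(dimethoxymethyl)-2-ethenyl-5-(PMBO)-6-[2-(TESO)ethyl]cyclohexan-1-one
Conditions: PhI(OCOCF3)2, NaHCO3, MeOH, CH2Cl2, 0 °C
Reagents that add atoms: methanol CO
Why: Oxidative dethioacetalisation by trivalent iodine in methanol should turn the dithiane into the dimethyl acetal, an aldehyde mask that tolerates the later oxidants.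

Step 12
Reactants: 16 acetal ketone (product of step 11); 17 tert-butyldimethyl(prop-2-yn-1-yloxy)silane
Product: 19 (1S,2S,3R,5R,6R)-1-[3-(TBSO)prop-1-yn-1-yl]-3-(dimethoxymethyl)-2-ethenyl-5-(PMBO)-6-[2-(TESO)ethyl]cyclohexan-1-ol, via lithium acetylide 18 (not isolated)
Conditions: 17, n-BuLi, THF, −78 °C; then anhydrous CeCl3, 16, −78 °C
Reagents that add atoms: none
Why: 1,2-Addition of the acetylide with CeCl3 to suppress enolisation of the α-vinyl ketone; attack anti to the axial C8 ether is expected, but either carbinol epimer is usable because this carbon becomes sp2 in step 13.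

Step 13
Reactants: 19 1-alkynyl-2-vinylcyclohexanol (product of step 12)
Product: 22 (2E,5E,7R,9R,10R)-3-(TBSOCH2)-7-(dimethoxymethyl)-9-(PMBO)-10-[2-(TESO)ethyl]cyclodeca-2,5-dien-1-one, via potassium alkoxide 20 (not isolated), via potassium allenolate 21 (not isolated)
Conditions: KH, 18-crown-6, THF, 0 °C to 25 °C; then AcOH, THF, −78 °C
Reagents that add atoms: none
Why: Deprotonation gives alkoxide 20, and a charge-accelerated [3,3]-sigmatropic shift (anionic oxy-Cope rearrangement in its acetylenic form; the closest known type is the ring expansion of 1-alkynyl-2-vinylcycloalkanols to cyclodeca-2,5-dienones) joins the vinyl terminus C3 to the alkyne terminus C4 while the C1–C6 bond breaks. The ten-membered carbocycle is therefore closed by a four-atom ring expansion of the cyclohexane through a six-centre chair-like transition state, not by an end-to-end cyclisation, so no high dilution is needed. No new stereocentre is created: C7, C8 and C10 are spectators, the stereocentres at C1 and C6 are erased, and the trans C1=C2 bond follows from the diequatorial vinyl and alkynyl groups. C-protonation of allenolate 21 at C5 from the open face syn to the exocyclic CH2OTBS group should give the ring-cis C4=C5 enone (2E by the sequence rule), which is also the less strained isomer. The step needs the sigmatropic shift to outrun loss of the acetylide and proton transfer; the tertiary alkoxide, the crown-ether-separated potassium ion, the gauche vinyl and alkynyl groups and the cold acidic quench should secure this.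

Step 14
Reactants: 22 cyclodeca-2,5-dienone (product of step 13)
Product: 23 (1S,2E,5E,7R,9R,10S)-3-(TBSOCH2)-7-(dimethoxymethyl)-9-(PMBO)-10-[2-(TESO)ethyl]cyclodeca-2,5-dien-1-ol
Conditions: Zn(BH4)2, Et2O, −30 °C
Reagents that add atoms: none
Why: Chelation-controlled 1,2-reduction in which divalent zinc bridging the ketone and the C8 PMB ether should direct hydride to the face anti to the C7 side chain, giving the C6 carbinol cis to both O8 and the side chain.

Step 15
Reactants: 23 allylic alcohol (product of step 14)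
Product: 24 (1S,2E,5E,7R,9R,10S)-3-(TBSOCH2)-7-(dimethoxymethyl)-10-(2-hydroxyethyl)-9-(PMBO)cyclodeca-2,5-dien-1-ol
Conditions: PPTS (cat.), MeOH, 0 °C
Reagents that add atoms: none
Why: Acid-catalysed methanolysis should remove the primary TES ether selectively, while the bulkier TBS ether and the dimethyl acetal (stable in methanol) survive.

Step 16
Reactants: 24 diol (product of step 15)
Product: 26 (3aR,4R,6R,7E,10E,11aS)-10-(TBSOCH2)-6-(dimethoxymethyl)-4-(PMBO)-3a,4,5,6,9,11a-hexahydrocyclodeca[b]furan-2(3H)-one, via lactol 25 (not isolated)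
Conditions: TEMPO (20 mol %), PhI(OAc)2 (2.5 equiv), CH2Cl2, 25 °C
Reagents that add atoms: none
Why: TEMPO-catalysed oxidation of the primary alcohol, capture of the aldehyde by the cis C6 hydroxyl as a lactol and further oxidation should give the cis-fused γ-lactone.

Step 17
Reactants: 26 γ-lactone (product of step 16)
Product: 29 (3aR,4R,6R,7E,10E,11aS)-10-(TBSOCH2)-6-(dimethoxymethyl)-3-methylidene-4-(PMBO)-3a,4,5,6,9,11a-hexahydrocyclodeca[b]furan-2(3H)-one, via Mannich base 27 (not isolated), via methiodide 28 (not isolated)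
Conditions: LiN(iPr)2, THF, −78 °C; Eschenmoser's salt (Me2N=CH2 I), −78 °C to 0 °C; then MeI, MeOH, 25 °C; then NaHCO3 (aq), CH2Cl2
Reagents that add atoms: N,N-dimethylmethyleneiminium iodide C=[N+](C)C.[I-]
Why: α-Aminomethylation of the lactone enolate with Eschenmoser's salt, quaternisation and Hofmann-type elimination (Mannich–elimination methylenation) at the only enolisable carbonyl position.

Step 18
Reactants: 29 α-methylene lactone (product of step 17)
Product: 30 (3aR,4R,6R,7E,10E,11aS)-10-(TBSOCH2)-6-(dimethoxymethyl)-4-hydroxy-3-methylidene-3a,4,5,6,9,11a-hexahydrocyclodeca[b]furan-2(3H)-one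
Conditions: DDQ, CH2Cl2, pH 7 phosphate buffer, 0 °C
Reagents that add atoms: none
Why: Oxidative cleavage of the PMB ether by DDQ through the stabilised benzylic cation, under buffered conditions that should spare the acetal and the silyl ether.

Step 19
Reactants: 30 C8 alcohol (product of step 18)
Product: 31 (3aR,4R,6R,7E,10E,11aS)-10-(TBSOCH2)-6-(dimethoxymethyl)-3-methylidene-2-oxo-2,3,3a,4,5,6,9,11a-octahydrocyclodeca[b]furan-4-yl 3-methylbutanoate
Conditions: 3-methylbutanoic anhydride, Et3N, DMAP (cat.), CH2Cl2, 0 °C to 25 °C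
Reagents that add atoms: 3-methylbutanoic anhydride CC(C)CC(=O)OC(=O)CC(C)C
Why: DMAP-catalysed acyl transfer to the secondary C8 alcohol, with retention at C8.

Step 20
Reactants: 31 protected ester (product of step 19)
Product: 33 (3aR,4R,6E,10E,11aS)-6-formyl-10-(hydroxymethyl)-3-methylidene-2-oxo-2,3,3a,4,5,8,9,11a-octahydrocyclodeca[b]furan-4-yl 3-methylbutanoate, via β,γ-unsaturated aldehyde 32 (not isolated)
Conditions: HF (aq, 48 %), MeCN, 0 °C; then Et3N (cat.), CH2Cl2, 25 °C
Reagents that add atoms: water O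
Why: Acid cleaves the silyl ether and hydrolyses the acetal, and amine-mediated equilibration through the dienolate should move the C1=C2 bond into conjugation (erasing C10) and settle on the more stable ring-cis enal of the target.

**Compound list**
1 | 2-iodocyclohex-2-en-1-one | O=C1CCCC=C1I | starting material
2 | (R)-2-iodocyclohex-2-en-1-ol | O[C@@H]1CCCC=C1I | intermediate
3 | (6R)-1-iodo-6-(PMBO)cyclohex-1-ene | COc1ccc(CO[C@@H]2CCCC=C2I)cc1 | intermediate
4 | [(6R)-6-(PMBO)cyclohex-1-en-1-yl]lithium | COc1ccc(CO[C@@H]2CCCC=C2[Li])cc1 | intermediate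
5 | 2-[(6R)-6-(PMBO)cyclohex-1-en-1-yl]ethan-1-ol | COc1ccc(CO[C@@H]2CCCC=C2CCO)cc1 | intermediate
6 | (6R)-6-(PMBO)-1-[2-(TESO)ethyl]cyclohex-1-ene | COc1ccc(CO[C@@H]2CCCC=C2CCO[Si](CC)(CC)CC)cc1 | intermediate
7 | 9-[(1R,2S,3R)-3-(PMBO)-2-[2-(TESO)ethyl]cyclohexyl]-9-borabicyclo[3.3.1]nonane | C1CCC2CCCC1B2[C@@H]1CCC[C@@H](OCc2ccc(OC)cc2)[C@H]1CCO[Si](CC)(CC)CC | intermediate
8 | (1R,2S,3R)-3-(PMBO)-2-[2-(TESO)ethyl]cyclohexan-1-ol | O[C@@H]1CCC[C@@H](OCc2ccc(OC)cc2)[C@H]1CCO[Si](CC)(CC)CC | intermediate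
9 | (2R,3R)-3-(PMBO)-2-[2-(TESO)ethyl]cyclohexan-1-one | O=C1CCC[C@@H](OCc2ccc(OC)cc2)[C@H]1CCO[Si](CC)(CC)CC | intermediate
10 | (5R,6R)-5-(PMBO)-6-[2-(TESO)ethyl]-1-(trimethylsilyloxy)cyclohex-1-ene | C[Si](C)(C)OC1=CCC[C@@H](OCc2ccc(OC)cc2)[C@H]1CCO[Si](CC)(CC)CC | intermediate
11 | (5R,6R)-5-(PMBO)-6-[2-(TESO)ethyl]cyclohex-2-en-1-one | O=C1C=CC[C@@H](OCc2ccc(OC)cc2)[C@H]1CCO[Si](CC)(CC)CC | intermediate
12 | (5R,6R)-2-iodo-5-(PMBO)-6-[2-(TESO)ethyl]cyclohex-2-en-1-one | O=C1C(I)=CC[C@@H](OCc2ccc(OC)cc2)[C@H]1CCO[Si](CC)(CC)CC | intermediate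
13 | (5R,6R)-2-ethenyl-5-(PMBO)-6-[2-(TESO)ethyl]cyclohex-2-en-1-one | O=C1C(C=C)=CC[C@@H](OCc2ccc(OC)cc2)[C@H]1CCO[Si](CC)(CC)CC | intermediate
14 | lithium dienolate of 15 (O–Li on C6, C6=C1, vinyl on C1) | [Li]OC1=C(C=C)[C@H](C2SCCCS2)C[C@@H](OCc2ccc(OC)cc2)[C@H]1CCO[Si](CC)(CC)CC | intermediate
15 | (2S,3R,5R,6R)-3-(1,3-dithian-2-yl)-2-ethenyl-5-(PMBO)-6-[2-(TESO)ethyl]cyclohexan-1-one | O=C1[C@@H](C=C)[C@H](C2SCCCS2)C[C@@H](OCc2ccc(OC)cc2)[C@H]1CCO[Si](CC)(CC)CC | intermediate
16 | (2S,3R,5R,6R)-3-(dimethoxymethyl)-2-ethenyl-5-(PMBO)-6-[2-(TESO)ethyl]cyclohexan-1-one | O=C1[C@@H](C=C)[C@H](C(OC)OC)C[C@@H](OCc2ccc(OC)cc2)[C@H]1CCO[Si](CC)(CC)CC | intermediate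
17 | tert-butyldimethyl(prop-2-yn-1-yloxy)silane | C#CCO[Si](C)(C)C(C)(C)C | starting material
18 | lithium acetylide of 17 | [Li]C#CCO[Si](C)(C)C(C)(C)C | intermediate
19 | (1S,2S,3R,5R,6R)-1-[3-(TBSO)prop-1-yn-1-yl]-3-(dimethoxymethyl)-2-ethenyl-5-(PMBO)-6-[2-(TESO)ethyl]cyclohexan-1-ol | CC(C)(C)[Si](C)(C)OCC#C[C@]1(O)[C@@H](C=C)[C@H](C(OC)OC)C[C@@H](OCc2ccc(OC)cc2)[C@H]1CCO[Si](CC)(CC)CC | intermediate
20 | potassium alkoxide of 19 | [K+].CC(C)(C)[Si](C)(C)OCC#C[C@]1([O-])[C@@H](C=C)[C@H](C(OC)OC)C[C@@H](OCc2ccc(OC)cc2)[C@H]1CCO[Si](CC)(CC)CC | intermediate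
21 | potassium cyclodeca-1,2,5-trien-1-olate (allenolate of 22) | [K+].[O-]C1=C=C(CO[Si](C)(C)C(C)(C)C)C/C=C/[C@H](C(OC)OC)C[C@@H](OCc2ccc(OC)cc2)[C@H]1CCO[Si](CC)(CC)CC | intermediate
22 | (2E,5E,7R,9R,10R)-3-(TBSOCH2)-7-(dimethoxymethyl)-9-(PMBO)-10-[2-(TESO)ethyl]cyclodeca-2,5-dien-1-one | O=C1/C=C(/CO[Si](C)(C)C(C)(C)C)C/C=C/[C@H](C(OC)OC)C[C@@H](OCc2ccc(OC)cc2)[C@H]1CCO[Si](CC)(CC)CC | intermediate
23 | (1S,2E,5E,7R,9R,10S)-3-(TBSOCH2)-7-(dimethoxymethyl)-9-(PMBO)-10-[2-(TESO)ethyl]cyclodeca-2,5-dien-1-ol | O[C@H]1/C=C(/CO[Si](C)(C)C(C)(C)C)C/C=C/[C@H](C(OC)OC)C[C@@H](OCc2ccc(OC)cc2)[C@H]1CCO[Si](CC)(CC)CC | intermediate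
24 | (1S,2E,5E,7R,9R,10S)-3-(TBSOCH2)-7-(dimethoxymethyl)-10-(2-hydroxyethyl)-9-(PMBO)cyclodeca-2,5-dien-1-ol | O[C@H]1/C=C(/CO[Si](C)(C)C(C)(C)C)C/C=C/[C@H](C(OC)OC)C[C@@H](OCc2ccc(OC)cc2)[C@H]1CCO | intermediate
25 | lactol (2-hydroxy analogue of 26, anomer mixture) | C1C(O)O[C@H]2/C=C(/CO[Si](C)(C)C(C)(C)C)C/C=C/[C@H](C(OC)OC)C[C@@H](OCc3ccc(OC)cc3)[C@@H]12 | intermediate
26 | (3aR,4R,6R,7E,10E,11aS)-10-(TBSOCH2)-6-(dimethoxymethyl)-4-(PMBO)-3a,4,5,6,9,11a-hexahydrocyclodeca[b]furan-2(3H)-one | C1C(=O)O[C@H]2/C=C(/CO[Si](C)(C)C(C)(C)C)C/C=C/[C@H](C(OC)OC)C[C@@H](OCc3ccc(OC)cc3)[C@@H]12 | intermediate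
27 | 3-[(dimethylamino)methyl] derivative of 26 (C3 configuration open) | CN(C)CC1C(=O)O[C@H]2/C=C(/CO[Si](C)(C)C(C)(C)C)C/C=C/[C@H](C(OC)OC)C[C@@H](OCc3ccc(OC)cc3)[C@@H]12 | intermediate
28 | trimethylammonium iodide of 27 | [I-].C[N+](C)(C)CC1C(=O)O[C@H]2/C=C(/CO[Si](C)(C)C(C)(C)C)C/C=C/[C@H](C(OC)OC)C[C@@H](OCc3ccc(OC)cc3)[C@@H]12 | intermediate
29 | (3aR,4R,6R,7E,10E,11aS)-10-(TBSOCH2)-6-(dimethoxymethyl)-3-methylidene-4-(PMBO)-3a,4,5,6,9,11a-hexahydrocyclodeca[b]furan-2(3H)-one | C=C1C(=O)O[C@H]2/C=C(/CO[Si](C)(C)C(C)(C)C)C/C=C/[C@H](C(OC)OC)C[C@@H](OCc3ccc(OC)cc3)[C@@H]12 | intermediate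
30 | (3aR,4R,6R,7E,10E,11aS)-10-(TBSOCH2)-6-(dimethoxymethyl)-4-hydroxy-3-methylidene-3a,4,5,6,9,11a-hexahydrocyclodeca[b]furan-2(3H)-one | C=C1C(=O)O[C@H]2/C=C(/CO[Si](C)(C)C(C)(C)C)C/C=C/[C@H](C(OC)OC)C[C@@H](O)[C@@H]12 | intermediate
31 | (3aR,4R,6R,7E,10E,11aS)-10-(TBSOCH2)-6-(dimethoxymethyl)-3-methylidene-2-oxo-2,3,3a,4,5,6,9,11a-octahydrocyclodeca[b]furan-4-yl 3-methylbutanoate | C=C1C(=O)O[C@H]2/C=C(/CO[Si](C)(C)C(C)(C)C)C/C=C/[C@H](C(OC)OC)C[C@@H](OC(=O)CC(C)C)[C@@H]12 | intermediate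
32 | (3aR,4R,6R,7E,10E,11aS)-6-formyl-10-(hydroxymethyl)-3-methylidene-2-oxo-2,3,3a,4,5,6,9,11a-octahydrocyclodeca[b]furan-4-yl 3-methylbutanoate | C=C1C(=O)O[C@H]2/C=C(/CO)C/C=C/[C@H](C=O)C[C@@H](OC(=O)CC(C)C)[C@@H]12 | intermediate
33 | (3aR,4R,6E,10E,11aS)-6-formyl-10-(hydroxymethyl)-3-methylidene-2-oxo-2,3,3a,4,5,8,9,11a-octahydrocyclodeca[b]furan-4-yl 3-methylbutanoate | C=C1C(=O)O[C@H]2/C=C(/CO)CC/C=C(/C=O)C[C@@H](OC(=O)CC(C)C)[C@@H]12 | target

**Totals and risks**
Total step count: 20. Longest linear sequence: 20 steps (1 to 33); alkyne 17 enters as a commercial component in step 12.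

Step 13. Loss of the acetylide from alkoxide 20, or base-induced migration of the C1=C2 bond into conjugation with the new dienone, may compete with or follow the sigmatropic shift. The fallback removes the alkoxide and runs the rearrangement on a neutral silyl ether. It sets out from 19: silylation (Me3SiCl, imidazole, DMF) should give the trimethylsilyl ether of 19 F1; heating in degassed 1,2-dichlorobenzene at about 190 °C in a sealed tube should effect the thermal siloxy-Cope rearrangement to the trimethylsilyl allenyl ether F2; buffered desilylation (Bu4NF, AcOH, THF, −78 °C) should protonate C5 and rejoin the route at 22.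

Step 14. Facial selectivity of hydride delivery may be poor in the flexible ten-membered ring, or conjugate reduction may intervene.

Step 10. Competing 1,2-addition to the cross-conjugated dienone 13, its dimerisation, or γ-protonation of dienolate 14 to the conjugated ethylidene ketone may erode the step. The fallback avoids the dienone and brings in the vinyl group after the conjugate addition. It sets out from 11 (steps 8 and 9 are then skipped): conjugate addition of 2-lithio-1,3-dithiane (THF, HMPA, −78 °C) and trapping of the regiodefined lithium enolate with (phenylseleno)acetaldehyde should give the β-hydroxy selenide F3; MsCl and Et3N (CH2Cl2, 0 °C) should eliminate the hydroxyl and phenylseleno groups to the vinyl group and rejoin the route at 15.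

Further compounds
F1 | step 13 | trimethylsilyl ether of 19 | CC(C)(C)[Si](C)(C)OCC#C[C@]1(O[Si](C)(C)C)[C@@H](C=C)[C@H](C(OC)OC)C[C@@H](OCc2ccc(OC)cc2)[C@H]1CCO[Si](CC)(CC)CC
F2 | step 13 | trimethylsilyl allenyl ether (1-trimethylsilyloxycyclodeca-1,2,5-triene corresponding to 21) | C[Si](C)(C)OC1=C=C(CO[Si](C)(C)C(C)(C)C)C/C=C/[C@H](C(OC)OC)C[C@@H](OCc2ccc(OC)cc2)[C@H]1CCO[Si](CC)(CC)CC
F3 | step 10 | β-hydroxy selenide (2-[1-hydroxy-2-(phenylseleno)ethyl] analogue of 15, carbinol configuration open) | O=C1[C@@H](C(O)C[Se]c2ccccc2)[C@H](C3SCCCS3)C[C@@H](OCc2ccc(OC)cc2)[C@H]1CCO[Si](CC)(CC)CC
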